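| flask | electrophile | nucleophile | free base | protic impurity | remark | time |
|---|---|---|---|---|---|---|
| beta | 0.31 M | 0.95 equiv | 3.8 equiv | 0.031 M | run made earlier |  |
| delta | 0.31 M | 0.95 equiv | 4.6 equiv | 0.031 M | run made earlier |  |
| zeta | 0.31 M | 0.95 equiv | 5 equiv | 0.031 M | run made earlier |  |
| amber | 0.31 M | 0.950 equiv | 6.00 equiv | 0.0310 M |  | 15 h |
| violet | 0.31 M | 0.950 equiv | 3.00 equiv | 0.0310 M |  | 15 h |

| run | time / h | electrophile / % | target / % |
|---|---|---|---|
| beta | 1.33 | 48.6 | 45.8 |
| beta | 4.00 | 23.3 | 63.9 |
| beta | 8.00 | 15.2 | 69.9 |
| beta | 10.0 | 16.2 | 72.7 |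
| beta | 15.0 | 16.0 | 74.3 |
| delta | 1.33 | 44.5 | 46.9 |
| delta | 4.00 | 26.0 | 67.1 |
| delta | 8.00 | 17.3 | 71.4 |
| delta | 10.0 | 15.7 | 73.1 |
| delta | 15.0 | 15.1 | 73.7 |
| zeta | 1.33 | 43.8 | 48.0 |
| zeta | 2.50 | 30.8 | 59.8 |
| zeta | 4.00 | 22.6 | 64.6 |
| zeta | 8.00 | 17.2 | 70.5 |
| zeta | 15.0 | 16.1 | 73.1 |

(readings scatter by 1 percentage point)

- the earlier runs were read with a standard deviation of 1 percentage point

- part of the electrophile that has reacted at the end, amber
- part of the electrophile that has reacted at the end, violet
- what raising the equivalents of free base from its lowest to its highest value here does to the part of the electrophile that has reacted (changes below 5 percentage points count as none) (no change / it rises / it falls)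

1. I began from an impossibility: if electrophile and nucleophile react one for one, a charge of 0.95 equiv of nucleophile in beta, delta and zeta cannot use up the electrophile.

2. I supposed that the protic impurity, 10.0% of the electrophile charge, also takes nucleophile one for one. That gave the spendable nucleophile, the nucleophile charged minus the impurity, as a fraction of the electrophile charge 85.0%. It makes nucleophile the limiting reagent and leaves 15.0% of the electrophile.

3. Fast rung: beta still held 48.6% of its electrophile at 1.33 h, and zeta, with more free base, read 43.8%.

4. Middle rung: by 8.00 h, beta read 15.2%.

5. Slow rung: at 15.0 h, beta, delta and zeta read 16.0%, 15.1% and 16.1%, close to the 15.0% I had reckoned.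

6. I froze the free base, since even violet's 3.00 equiv exceeds the spendable nucleophile. With 3.00 equiv above the spendable nucleophile, the free base stays out of the count, and 15 h lies later than the 8.00 h by which beta's electrophile readings had levelled. I expected 85.0% reacted in both amber and violet.

7. The forecast gave 85% for amber, 84% for violet and no change. It read the stall as one that “looks like an equilibrium or deactivation that doesn't depend on base”, a different ground from mine, and its violet value differs slightly from mine.

8. The flasks gave 84.8% for amber and 84.8% for violet, so no change, with a shift of 0.073 points.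

    electrophile + nucleophile → acid set free + target (k = 0.00190 /M/s)
    nucleophile + acid set free ⇌ protonated nucleophile, settled at all times (K = 820 /M)
    acid set free + free base ⇌ salt of the base (K = 90000 /M, k = 0.0180 /M/s)
    nucleophile + protic impurity → quenched reagent (k = 0.0440 /M/s)
    target ⇌ isomer of the product (K = 0.160, k = 5.60 × 10⁻⁴ /s)

9. In violet, the half-life of nucleophile by the quench step alone was 0.14 h, shorter than the 0.34 h of electrophile by the main step alone, each with the other concentrations as charged, and both are short against 15 h. At 15.0 h violet kept 0.25% of its nucleophile and 0% of its protic impurity, and 84.8% of its electrophile had reacted, against a spendable 85.0%.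

10. Take violet with 0.240 equiv of nucleophile: the same subtraction gives 14.0%. That flask computed 14.3% reacted, with 0% of its nucleophile left.

All runs are simulated for substances that don't exist; noise was put on by code.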